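**Retrosynthetic overview**
- Target 10 ⇐ 5-exo-tet opening of the (R,R)-aryl epoxide 9 by the primary hydroxyl. This forms the only ring, in the last step, as in the norlignan pathway (agatharesinol/sequirin-type diol → epoxide → tetrahydrofuran).
- 9 ⇐ reagent-controlled epoxidation of the unprotected ene-diol 8, run in the same pot as the ring closure.
- 8 ⇐ cross-metathesis of vinyl diol 6 with 3,4-dimethoxystyrene 7.
- 6 ⇐ anti-selective catalytic asymmetric cinnamylboration of silyloxyacetaldehyde 3 with (E)-boronate 2, which sets both backbone stereocentres.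
- 2 ⇐ 4-methoxycinnamyl alcohol 1.

Assumption: (S)-TRIP is taken to direct Si-face allylboration of aldehyde 3 (mirror image of the (R)-TRIP/benzaldehyde → (R)-alcohol case, recalled rather than checked); if the product proves antipodal, (R)-TRIP is used and nothing else changes.

**Step 1**
Reactants: 1 (E)-3-(4-methoxyphenyl)prop-2-en-1-ol (4-methoxycinnamyl alcohol)
Product: 2 2-[(2E)-3-(4-methoxyphenyl)prop-2-en-1-yl]-4,4,5,5-tetramethyl-1,3,2-dioxaborolane
Conditions: B2pin2 (1.2 equiv), Pd(MeCN)4(BF4)2 (5 mol%), DMSO–MeOH 1:1, 40 °C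
Reagents that add atoms: bis(pinacolato)diboron, CC1(C)OB(OC1(C)C)B1OC(C)(C)C(C)(C)O1
Why: Pd-catalysed allylic borylation of the alcohol through an η3-cinnamyl-palladium intermediate that is borylated at the unhindered terminus, giving the linear (E)-allylboronate; no stereocentre is formed.

**Step 2**
Reactants: 2 (E)-4-methoxycinnamyl pinacol boronate; 3 (tert-butyldimethylsilyloxy)acetaldehyde
Product: 6 (2S,3R)-3-(4-methoxyphenyl)pent-4-ene-1,2-diol, via O-Bpin borate of the homoallylic alcohol 4 (not isolated), via TBS-protected homoallylic alcohol 5 (not isolated)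
Conditions: (S)-TRIP (5 mol%), 4 Å MS, toluene, −30 °C; then 2 M aq. HCl–THF, rt
Reagents that add atoms: none
Why: Chiral-phosphoric-acid-catalysed allylboration through a closed chair (Zimmerman–Traxler) transition state, in which the (E)-boronate gives the anti product and (S)-TRIP selects the aldehyde Si face, so C2 (S) and C3 (R) are set together, after which aqueous acid hydrolyses the borate and the primary TBS ether.

**Step 3**
Reactants: 6 (2S,3R)-3-(4-methoxyphenyl)pent-4-ene-1,2-diol; 7 4-ethenyl-1,2-dimethoxybenzene (3,4-dimethoxystyrene, 3 equiv)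
Product: 8 (2S,3R,4E)-5-(3,4-dimethoxyphenyl)-3-(4-methoxyphenyl)pent-4-ene-1,2-diol
Conditions: Hoveyda–Grubbs II (5 mol%), 1,4-benzoquinone (10 mol%), CH2Cl2, 40 °C
Reagents that add atoms: none
Why: Olefin cross-metathesis of a hindered terminal alkene with excess styrene gives the thermodynamically preferred (E)-styrene, with benzoquinone suppressing Ru–H isomerisation of the allylic/benzylic C3–H, so neither stereocentre is touched.

**Step 4**
Reactants: 8 (2S,3R,4E)-5-(3,4-dimethoxyphenyl)-3-(4-methoxyphenyl)pent-4-ene-1,2-diol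
Product: 10 (3S,4R,5S)-5-[(R)-(3,4-dimethoxyphenyl)(hydroxy)methyl]-4-(4-methoxyphenyl)oxolan-3-ol, via epoxy diol 9 (not isolated)
Conditions: D-fructose-derived Shi ketone (30 mol%), Oxone (1.5 equiv), K2CO3, nBu4NHSO4 (cat.), MeCN–DMM/aq. Na2B4O7–Na2EDTA (pH 10.5), 0 °C; then 2 M aq. KOH to pH ≥ 13.5, 0 °C → rt
Reagents that add atoms: Oxone (potassium peroxymonosulfate), [K+].OOS(=O)(=O)[O-]
Why: Shi asymmetric epoxidation (reagent-controlled spiro transition state, as for trans-β-methylstyrene) gives the (2R,3R)-epoxide of the trans-styrene, and at high pH the primary alkoxide opens it 5-exo-tet at the non-benzylic carbon with inversion (Baldwin-favoured intramolecular epoxide opening), which sets ring C5 (S), keeps the carbinol carbon (R) and places all three ring substituents cis.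

**Compound list**
1 | (E)-3-(4-methoxyphenyl)prop-2-en-1-ol | COc1ccc(/C=C/CO)cc1 | starting material
2 | 2-[(2E)-3-(4-methoxyphenyl)prop-2-en-1-yl]-4,4,5,5-tetramethyl-1,3,2-dioxaborolane | COc1ccc(/C=C/CB2OC(C)(C)C(C)(C)O2)cc1 | intermediate
3 | (tert-butyldimethylsilyloxy)acetaldehyde | CC(C)(C)[Si](C)(C)OCC=O | starting material
4 | pinacol borate ester of (2S,3R)-1-(tert-butyldimethylsilyloxy)-3-(4-methoxyphenyl)pent-4-en-2-ol (O–Bpin on the C2 oxygen) | CC(C)(C)[Si](C)(C)OC[C@@H](OB1OC(C)(C)C(C)(C)O1)[C@H](C=C)c1ccc(OC)cc1 | intermediate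
5 | (2S,3R)-1-(tert-butyldimethylsilyloxy)-3-(4-methoxyphenyl)pent-4-en-2-ol | CC(C)(C)[Si](C)(C)OC[C@@H](O)[C@H](C=C)c1ccc(OC)cc1 | intermediate
6 | (2S,3R)-3-(4-methoxyphenyl)pent-4-ene-1,2-diol | OC[C@@H](O)[C@H](C=C)c1ccc(OC)cc1 | intermediate
7 | 4-ethenyl-1,2-dimethoxybenzene | C=Cc1ccc(OC)c(OC)c1 | starting material
8 | (2S,3R,4E)-5-(3,4-dimethoxyphenyl)-3-(4-methoxyphenyl)pent-4-ene-1,2-diol | OC[C@@H](O)[C@H](/C=C/c1ccc(OC)c(OC)c1)c1ccc(OC)cc1 | intermediate
9 | (2S,3R)-3-[(2R,3R)-3-(3,4-dimethoxyphenyl)oxiran-2-yl]-3-(4-methoxyphenyl)propane-1,2-diol | OC[C@@H](O)[C@H]([C@H]1O[C@@H]1c1ccc(OC)c(OC)c1)c1ccc(OC)cc1 | intermediate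
10 | (3S,4R,5S)-5-[(R)-(3,4-dimethoxyphenyl)(hydroxy)methyl]-4-(4-methoxyphenyl)oxolan-3-ol | COc1ccc([C@H]2[C@@H]([C@H](O)c3ccc(OC)c(OC)c3)OC[C@H]2O)cc1 | target

**Totals**
Total steps: 4. Longest linear sequence: 4 (1 → 2 → 6 → 8 → 10).

**Steps most likely to fail, with fallbacks**

Step 4 (highest risk). The electron-rich benzylic C–O bond of epoxide 9 can ionise in the aqueous medium and be trapped at the benzylic carbon, giving the 2-aryl-tetrahydrofuran or tetrahydropyran isomers, before the base-driven 5-exo closure takes over. The fallback sets out from 8 and returns at 10. Both hydroxyls of 8 are silylated (TESCl, imidazole, DMF) to the 1,2-bis(triethylsilyl) ether of 8, F1. Shi epoxidation with the same ketone gives the bis(triethylsilyl) ether of epoxy diol 9, F2, which carries no internal nucleophile and is extracted at once into Et3N-buffered ether. TBAF in dry THF at 0 °C then unmasks the alkoxides in a non-ionising medium, and the primary alkoxide closes the ring 5-exo to 10.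

Step 2. Enantio- and diastereoselectivity could erode with the α-silyloxy aldehyde and the γ-aryl boronate, and the sense of induction rests on analogy. The fallback sets out from 3 and returns at 5. Aldehyde 3 is coupled with commercial 1-methoxy-4-(prop-1-yn-1-yl)benzene (COc1ccc(C#CC)cc1) by ruthenium-catalysed transfer hydrogenation (RuH2(CO)(PPh3)3, a Josiphos ligand, an arenesulfonic acid co-catalyst, 2-propanol as hydride donor, THF, 95 °C). The alkyne isomerises to the aryl allene, hydrometalation gives an (E)-σ-allylruthenium species, and chair-like carbonyl addition delivers the anti-(α-aryl)allylation product 5, which is then hydrolysed to 6 as before. No new compound is made (F0).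

Step 3. The electron-rich styrene can homodimerise to the stilbene, and Ru–H species can move the terminal alkene into conjugation and destroy C3. The fallback sets out from 6 and returns at 8. Cross-metathesis of 6 with vinylboronic acid pinacol ester (Hoveyda–Grubbs II, CH2Cl2, 40 °C) gives the (E)-alkenyl boronate (2S,3R,4E)-3-(4-methoxyphenyl)-5-(4,4,5,5-tetramethyl-1,3,2-dioxaborolan-2-yl)pent-4-ene-1,2-diol, F3. Suzuki–Miyaura coupling of F3 with 4-bromo-1,2-dimethoxybenzene (Pd(dppf)Cl2, K3PO4, dioxane–H2O, 60 °C) gives 8 with retention of the (E)-geometry.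

**Further compounds**
F1 | step 4 | 1,2-bis(triethylsilyl) ether of ene-diol 8 (configurations as in 8) | CC[Si](CC)(CC)OC[C@@H](O[Si](CC)(CC)CC)[C@H](/C=C/c1ccc(OC)c(OC)c1)c1ccc(OC)cc1
F2 | step 4 | 1,2-bis(triethylsilyl) ether of epoxy diol 9 ((R,R)-epoxide, backbone as in 9) | CC[Si](CC)(CC)OC[C@@H](O[Si](CC)(CC)CC)[C@H]([C@H]1O[C@@H]1c1ccc(OC)c(OC)c1)c1ccc(OC)cc1
F3 | step 3 | (2S,3R,4E)-3-(4-methoxyphenyl)-5-(4,4,5,5-tetramethyl-1,3,2-dioxaborolan-2-yl)pent-4-ene-1,2-diol | OC[C@@H](O)[C@H](/C=C/B1OC(C)(C)C(C)(C)O1)c1ccc(OC)cc1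
F0 | step 2 | none | none
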